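Readings and results were generated by integration with constants of no real substance.

In a one-step world each catalyst weighed in would work from the first second, and product would be sites times turnover rate times time. The bench you take over is not that world, so this note says what I count on.

| flask | left-handed substrate | right-handed substrate | partner | precatalyst | impurity | remark | time |
|---|---|---|---|---|---|---|---|
| red | 0.050 M | 0.050 M | 0.060 M (in portions, 4) | 12 mM | 6.2 mM | run made earlier; portions every 1.0 min |  |
| amber | 0.050 M | 0.050 M | 0.060 M (in portions, 4) | 53 mM | 6.2 mM | run made earlier; portions every 1.0 min |  |
| Tuesday's | 0.050 M | 0.050 M | 0.0600 M | 40 mM | 6.2 mM | everything together at the start | 0.80 h |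
| Monday's | 0.050 M | 0.050 M | 0.0600 M (in portions, 4) | 9.0 mM | 6.2 mM | the portions of partner follow each other after 1.0 min, the first at the start | 1.5 h |

| run | time / min | left-handed product / % | left-handed substrate / % |
|---|---|---|---|
| red | 6.00 | 2 | 52 |
| red | 15.0 | 2 | 47 |
| red | 30.0 | 6 | 42 |
| red | 50.0 | 13 | 40 |
| amber | 12.0 | 10 | 45 |
| amber | 25.0 | 12 | 35 |
| amber | 30.0 | 17 | 39 |
| amber | 50.0 | 12 | 35 |

(readings scatter by 1.5 percentage points)

1. which one finishes higher in amount of left-handed product, in percent of the left-handed substrate and right-handed substrate together charged ("neither" within 2 percentage points) (Tuesday's / Monday's / neither)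
2. amount of left-handed product at the end, in percent of the left-handed substrate and right-handed substrate together charged, Tuesday's
3. amount of left-handed product at the end, in percent of the left-handed substrate and right-handed substrate together charged, Monday's

- free catalyst is single-handed; left-handed substrate and right-handed substrate are mirror images of each other, charged as a racemate, each of them at the stated concentration

I take working catalyst W as precatalyst minus impurity, assuming each impurity takes one catalyst, as in an active-site titration. I then count f, the left-handed product made per working catalyst per minute, from the red run: 13% at 50.0 min on a W of 5.80 mM gives 0.0448 min⁻¹, a reading with a scatter of 1.5 percentage points on its product.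

Monday's has a W of 2.80 mM, so at this f each working catalyst makes left-handed product 4.03 times in 1.5 h, and I expect about 11.3% of it. Tuesday's, at the same f, asks for 72.7 mM of left-handed product, more than its partner charge of 0.0600 M, so I expect Tuesday's to run short of partner, the limiting reagent, within its time. The last three readings of the amber run average about 13.7% of left-handed product, and I suspect precatalyst shares in the partner; Tuesday's holds less precatalyst than amber, so I commit to that average or a little above for Tuesday's, and to Tuesday's finishing higher than Monday's.

Leave the portions alone, since they are over in 3.00 min, far less than Monday's 1.5 h. Add no precatalyst to Monday's, whose W of 2.80 mM is the difference between 9.0 mM and 6.2 mM and smaller than either.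

The forecast names Tuesday's, with 14.5% for it and 11% for Monday's, and says Tuesday's “should finish partner-limited”.

The flask gives 17.7% for Tuesday's and 12.7% for Monday's, so Tuesday's finishes higher.

    partner + free catalyst + left-handed substrate → free catalyst + left-handed product (k = 0.590 L² mol⁻² s⁻¹)
    partner + precatalyst → free catalyst + spent reagent (k = 0.0360 L mol⁻¹ s⁻¹)
    free catalyst + impurity → spent catalyst (k = 11.0 L mol⁻¹ s⁻¹)
    partner + free catalyst + right-handed substrate → free catalyst + right-handed product (k = 0.200 L² mol⁻² s⁻¹)

At the end of Monday's, free catalyst stands at 31.1% of the catalyst charged, which is 2.80 mM against my W of 2.80 mM, and its left-handed product counts 4.54 turnovers against my 4.03. Partner stands as a factor in the rate, so I scale f by it for the neighbour of Monday's with 0.24 M of partner and the same W, which gives 16.1 turnovers, or 45.2%. That neighbour ends with 40.2% of left-handed product.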